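In a closed, stirred vessel held at one temperature, L is down to 3.9% of its charge at 2.00 min in the gamma run, yet J goes on climbing after that, to 12.6% at 6.00 min.

| setting | zeta | gamma | teal | grey |
|---|---|---|---|---|
| L | 0.66 M | 2.5 M | 2.0 M | 0.50 M |
| temperature | 14 °C | 22 °C | 10 °C | 25 °C |
| remark | run made earlier | run made earlier |  |  |
| time |  |  | 12 min | 8.0 min |

| run | time / min | J / % | L / % |
|---|---|---|---|
| zeta | 2.50 | 2.1 | 18.1 |
| zeta | 5.00 | 4.9 | 4.6 |
| zeta | 6.00 | 6.8 | 2.2 |
| zeta | 10.0 | 10.4 | 1.7 |
| gamma | 0.667 | 2.4 | 23.8 |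
| gamma | 2.00 | 6.0 | 3.9 |
| gamma | 4.00 | 8.2 | 1.8 |
| gamma | 6.00 | 12.6 | 1.4 |

(scatter of a reading: 0.5 percentage points)

- the flask that ends with the higher amount of J, in percent of the L charged, or "neither" when 2 percentage points or less lies between them (teal / grey / neither)
- final J, as a percentage of the L charged, in teal
- final J, as a percentage of the L charged, in grey



I read this as an unseen pool filled quickly from L and drained slowly into J, so J rises towards a ceiling C, and its gap to C shrinks by a factor e in each pool life τ.

In gamma, J at 6.00 min is 2.10 times J at 2.00 min, and for such a curve that leaves a share 0.662 of the gap after 2.00 min. So C is 17.7%, and the time τ is 4.85 min: the pool life, the time in which the gap between J and C shrinks by a factor e. Both are readings with a scatter of 0.5 percentage points on each J.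

The opening pace of J, J over time at 2.00 min in gamma and at 5.00 min in zeta, is 3.06 times higher in gamma. I put all of that on the temperature, though c_L changes too, and shorten τ by the same factor per degree.

That gives 3.19 min for grey, shorter than its run, so J there is 16.3%. It gives 26.0 min for teal, longer than its run, so J there is 6.57%.

The forecast says grey, with 8.5% in teal and 18% in grey, holding that “most L goes to an unseen intermediate, which then feeds J slowly”.

The flasks give 6.07% in teal and 18.8% in grey, so grey ends higher, as I reckoned, though my grey figure is lower.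

    X → D (k = 0.210 min⁻¹, Ea = 89.0 kJ mol⁻¹)
    L ⇌ X (K = 20.0, k = 2.50 min⁻¹, Ea = 87.0 kJ mol⁻¹, ΔH = −46.0 kJ mol⁻¹)
    X ⇌ G (K = 1.50, k = 0.110 min⁻¹, Ea = 76.0 kJ mol⁻¹, ΔH = −14.0 kJ mol⁻¹)
    X → J (k = 0.0790 min⁻¹, Ea = 91.0 kJ mol⁻¹)
    2 L → Z (k = 0.240 M⁻¹ min⁻¹, Ea = 59.0 kJ mol⁻¹)
    (constants at 25 °C)

In grey, X is made 6.61 times faster than it is used at 0.271 min, but only 0.226 as fast at 8.00 min, and from 24.9% at 4.00 min to 8.10% at 8.00 min it falls with a life of 3.57 min, against my 3.19 min. In teal, X goes from 52.8% at 6.00 min to 40.3% at 12.0 min, a life of 22.2 min against my 26.0 min, longer than the run, and 40.3% of the charge still stands as X at the end.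

The data come from a simulation with constants of no real substance, noise included.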